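**Retrosynthetic overview**
1. Target ⇒ C8 alcohol 41 + angelic acid (last step); furanone ⇒ transannular oxa-Michael closure of a macrocyclic α'-hydroxy ynone; ten-membered ring ⇒ C1–C2 bond (iodoalkyne + aldehyde, Nozaki–Hiyama–Kishi).
2. (Z)-C4=C5 enyne ⇒ C5 aldehyde (iodo-Wittig olefination, then Sonogashira coupling).
3. Spiro-cyclohexene ⇒ two alkylations at C11 of the γ-lactone (butenyl, then 2-substituted allyl) + ring-closing metathesis; this fixes the 1,3-placement of the side chain and the C11 configuration.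
4. C8/C10 ⇒ methyl ketone + methyl pyruvate (copper–bis(oxazoline) Mukaiyama aldol), then chelation-controlled syn reduction; C6/C7 ⇒ ketoreductase reduction of a β-keto ester, then Fráter–Seebach allylation.
5. Ring order: γ-lactone (C6–O–C12) → spiro-cyclohexene → ten-membered carbocycle → furanone.

Assumption: atom labels C1–C15 are the germacranolide numbers of the target (C1 ketone, C2=C3, C4=C5, C6–O lactone, C7, C8–O ester, C9, C10 quaternary, C11 spiro, C12 lactone C=O); in these labels the target is 6S,7R,8R,10R,11S, 4Z, with a 6,7-cis lactone and a (Z)-angelate.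

**Step 1**
Reactants: 1 ethyl 4-chloro-3-oxobutanoate; 2 4-methoxybenzyl alcohol
Product: 3 ethyl 4-[(4-methoxybenzyl)oxy]-3-oxobutanoate
Conditions: NaH (2.1 equiv), THF, 0 °C to rt; aq. NH4Cl
Reagents that add atoms: none
Why: Williamson-type SN2 etherification in which the alkoxide displaces the primary chloride of the enolised (self-condensation-protected) keto ester.

**Step 2**
Reactants: 3 ethyl 4-[(4-methoxybenzyl)oxy]-3-oxobutanoate
Product: 4 ethyl (3R)-3-hydroxy-4-[(4-methoxybenzyl)oxy]butanoate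
Conditions: (R)-selective ketoreductase (KRED), NADP+ (cat.), i-PrOH (10% v/v), KH2PO4/K2HPO4 buffer pH 7.0, 30 °C
Reagents that add atoms: none
Why: Ketoreductase-catalysed asymmetric reduction (NADPH hydride to one carbonyl face, isopropanol-coupled cofactor recycling) of a 4-alkoxy-3-oxobutanoate, a standard substrate class, sets C6 as the first stereocentre in >99% ee.

**Step 3**
Reactants: 4 ethyl (3R)-3-hydroxy-4-[(4-methoxybenzyl)oxy]butanoate; 5 allyl bromide
Product: 6 ethyl (2S,3R)-3-hydroxy-4-[(4-methoxybenzyl)oxy]-2-(prop-2-enyl)butanoate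
Conditions: LiN(i-Pr)2 (2.2 equiv), THF, −78 to −20 °C; then 5, DMPU, −78 to −10 °C
Reagents that add atoms: none
Why: Fráter–Seebach alkylation: the chelated lithium alkoxide–enolate dianion is allylated on the face away from the C5 arm, setting C7 anti to the C6 hydroxyl (dr typically ≥95:5).

**Step 4**
Reactants: 6 ethyl (2S,3R)-3-hydroxy-4-[(4-methoxybenzyl)oxy]-2-(prop-2-enyl)butanoate
Product: 7 (2S,3R)-3-hydroxy-N-methoxy-4-[(4-methoxybenzyl)oxy]-N-methyl-2-(prop-2-enyl)butanamide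
Conditions: MeNH(OMe)·HCl, i-PrMgCl, THF, −20 to 0 °C
Reagents that add atoms: N,O-dimethylhydroxylamine hydrochloride CNOC.Cl
Why: Weinreb amide formation by magnesium amide aminolysis of the ester, the free hydroxyl being carried as its magnesium alkoxide.

**Step 5**
Reactants: 7 (2S,3R)-3-hydroxy-N-methoxy-4-[(4-methoxybenzyl)oxy]-N-methyl-2-(prop-2-enyl)butanamide
Product: 8 (3S,4R)-4-hydroxy-5-[(4-methoxybenzyl)oxy]-3-(prop-2-enyl)pentan-2-one
Conditions: MeMgBr (3.5 equiv), THF, −78 to 0 °C; aq. NH4Cl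
Reagents that add atoms: methylmagnesium bromide C[Mg]Br
Why: Grignard addition to the Weinreb amide stops at the chelated tetrahedral intermediate, giving the methyl ketone (C8, C9) without over-addition or C7 epimerisation.

**Step 6**
Reactants: 8 (3S,4R)-4-hydroxy-5-[(4-methoxybenzyl)oxy]-3-(prop-2-enyl)pentan-2-one
Product: 9 (3S,4R)-5-[(4-methoxybenzyl)oxy]-3-(prop-2-enyl)-2,4-bis(trimethylsilyloxy)pent-1-ene
Conditions: LiN(i-Pr)2 (2.3 equiv), Me3SiCl (3 equiv), THF, −78 °C (in situ quench)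
Reagents that add atoms: chlorotrimethylsilane C[Si](C)(C)Cl
Why: Kinetic deprotonation at the methyl group with in situ silyl trapping gives the less substituted enol silane and masks the C6 hydroxyl as a transient silyl ether.

**Step 7**
Reactants: 9 (3S,4R)-5-[(4-methoxybenzyl)oxy]-3-(prop-2-enyl)-2,4-bis(trimethylsilyloxy)pent-1-ene; 10 methyl pyruvate
Product: 12 methyl (2R,5S,6R)-2,6-dihydroxy-7-[(4-methoxybenzyl)oxy]-2-methyl-4-oxo-5-(prop-2-enyl)heptanoate, via bis-silyl aldol adduct 11 (not isolated)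
Conditions: [Cu((R,R)-t-Bu-box)](OTf)2 (10 mol %), THF, −78 °C; then 1 M HCl, THF, 0 °C
Reagents that add atoms: none
Why: Catalytic enantioselective Mukaiyama aldol: pyruvate chelates divalent copper inside the C2-symmetric bis(oxazoline) pocket, one ketone face is blocked and the enol silane sets the C10 tertiary carbinol (R) under catalyst control, after which acid removes both silyl groups.

**Step 8**
Reactants: 12 methyl (2R,5S,6R)-2,6-dihydroxy-7-[(4-methoxybenzyl)oxy]-2-methyl-4-oxo-5-(prop-2-enyl)heptanoate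
Product: 14 (3R,5R)-3-hydroxy-5-[(2R,3S)-2-hydroxy-1-[(4-methoxybenzyl)oxy]hex-5-en-3-yl]-3-methyloxolan-2-one, via triol ester 13 (not isolated)
Conditions: Et2BOMe (1.2 equiv), THF/MeOH 4:1, −78 °C; NaBH4; AcOH quench, MeOH co-evaporation; then PPTS (cat.), CH2Cl2, rt
Reagents that add atoms: none
Why: Narasaka–Prasad reduction: the secondary C6 hydroxyl (not the hindered tertiary one) forms the six-membered boron chelate and external hydride gives the 6,8-syn diol (C8 R); only the new C8 hydroxyl can then close a five-membered lactone onto the C1 ester, which tells O8 apart from O6.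

**Step 9**
Reactants: 14 (3R,5R)-3-hydroxy-5-[(2R,3S)-2-hydroxy-1-[(4-methoxybenzyl)oxy]hex-5-en-3-yl]-3-methyloxolan-2-one
Product: 16 (3R,5R)-3-hydroxy-5-[(2R,3R)-5-hydroxy-2-{[(4-methoxybenzyl)oxy]methyl}oxolan-3-yl]-3-methyloxolan-2-one (lactol; both anomers), via hydroxy aldehyde 15 (not isolated)
Conditions: OsO4 (2 mol %), NaIO4 (4 equiv), 2,6-lutidine, dioxane/H2O 3:1, rt
Reagents that add atoms: osmium tetroxide O=[Os](=O)(=O)=O (delivers the new oxygen; restored by sodium periodate [Na+].[O-]I(=O)(=O)=O)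
Why: Lemieux–Johnson oxidative cleavage of the only alkene gives the C12 aldehyde, which the free C6 hydroxyl traps as the five-membered lactol.

**Step 10**
Reactants: 16 lactol (both anomers)
Product: 17 (3R,5R)-3-hydroxy-5-[(2R,3R)-2-{[(4-methoxybenzyl)oxy]methyl}-5-oxooxolan-3-yl]-3-methyloxolan-2-one
Conditions: TEMPO (10 mol %), PhI(OAc)2 (1.5 equiv), CH2Cl2, rt
Reagents that add atoms: none
Why: Oxoammonium (TEMPO) oxidation of the lactol gives the 6,7-cis γ-lactone (C6–O–C12) while the tertiary alcohol is inert.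

**Step 11**
Reactants: 17 bis-lactone
Product: 18 (4R,5R)-5-{[(4-methoxybenzyl)oxy]methyl}-4-[(1R,3R)-1,3,4-trihydroxy-3-methylbutyl]oxolan-2-one
Conditions: BH3·SMe2 (2.2 equiv), NaBH4 (5 mol %), THF, 0 °C to rt; MeOH
Reagents that add atoms: none
Why: Hydroxyl-directed borane reduction (selective for α-hydroxy esters and lactones): the C10 hydroxyl binds borane and delivers hydride only to its own lactone carbonyl, leaving the unactivated C12 lactone intact.

**Step 12**
Reactants: 18 triol lactone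
Product: 19 (4R,5R)-4-{(1R)-1-hydroxy-2-[(4R)-2,2,4-trimethyl-1,3-dioxolan-4-yl]ethyl}-5-{[(4-methoxybenzyl)oxy]methyl}oxolan-2-one
Conditions: Me2C(OMe)2, PPTS (5 mol %), CH2Cl2, rt
Reagents that add atoms: 2,2-dimethoxypropane COC(C)(C)OC
Why: Acetonide formation under thermodynamic control selects the five-membered dioxolane of the terminal C1/C10 diol over a six-membered ketal with the C8 hydroxyl.

**Step 13**
Reactants: 19 acetonide alcohol
Product: 20 (4S,5R)-4-{(1R)-1-[(tert-butyldimethylsilyl)oxy]-2-[(4R)-2,2,4-trimethyl-1,3-dioxolan-4-yl]ethyl}-5-{[(4-methoxybenzyl)oxy]methyl}oxolan-2-one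
Conditions: TBSOTf, 2,6-lutidine, CH2Cl2, −78 to 0 °C
Reagents that add atoms: tert-butyldimethylsilyl trifluoromethanesulfonate CC(C)(C)[Si](C)(C)OS(=O)(=O)C(F)(F)F
Why: Silylation of the remaining hindered secondary alcohol with the reactive silyl triflate, done before any base treatment so the lactone cannot migrate to O8.

**Step 14**
Reactants: 20 silyl ether lactone; 21 4-iodobut-1-ene
Product: 22 lactone 20 carrying a but-3-enyl group at C11, trans to the C7 side chain
Conditions: LiN(i-Pr)2 (1.15 equiv), THF, −78 °C; 21 (3 equiv), DMPU, −78 to −30 °C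
Reagents that add atoms: none
Why: SN2 alkylation of the lactone enolate; the electrophile enters trans to the C7 side chain, but C11 is re-enolised in step 17, so only the constitution matters here.

**Step 15**
Reactants: 23 2-methylprop-2-en-1-ol; 24 1-bromo-3-methylbut-2-ene (prenyl bromide)
Product: 25 6-methyl-2-methylidenehept-5-en-1-ol
Conditions: n-BuLi (2.1 equiv), TMEDA, Et2O/hexane, 0 °C to rt; then 24, −78 °C to rt
Reagents that add atoms: none
Why: C-alkylation of the allylic dianion of methallyl alcohol (lithiated at the methyl group) with the allylic bromide.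

**Step 16**
Reactants: 25 6-methyl-2-methylidenehept-5-en-1-ol
Product: 26 2-(bromomethyl)-6-methylhepta-1,5-diene
Conditions: CBr4, PPh3, CH2Cl2, 0 °C
Reagents that add atoms: tetrabromomethane BrC(Br)(Br)Br
Why: Appel bromination; SN2 and SN2' substitution give the same allylic bromide.

**Step 17**
Reactants: 22 C11-butenyl lactone; 26 2-(bromomethyl)-6-methylhepta-1,5-diene
Product: 27 lactone with quaternary C11 bearing but-3-enyl (cis to the C7 side chain) and 6-methyl-2-methylidenehept-5-enyl (trans to it)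
Conditions: LiN(i-Pr)2 (1.3 equiv), THF/DMPU, −78 to −40 °C; then 26, −78 to −20 °C
Reagents that add atoms: none
Why: Alkylation of the α-substituted lactone enolate with a reactive allylic bromide on the face opposite the C7 side chain (the cis C6 substituent shields the same face), which sets the quaternary C11.

**Step 18**
Reactants: 27 dialkylated lactone
Product: 28 spirolactone: 7-(4-methylpent-3-enyl)-2-oxaspiro[4.5]dec-7-en-1-one with CH2OPMB at ring C3 (= C6) and the silyloxy acetonide side chain at ring C4 (= C7)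
Conditions: second-generation Grubbs catalyst (5 mol %), CH2Cl2 (5 mM), 40 °C
Reagents that add atoms: none
Why: Ring-closing metathesis between the terminal alkene and the 1,1-disubstituted alkene closes the six-membered ring (the only feasible ring size), placing the side chain 1,3 to the spiro centre; the trisubstituted prenyl-type alkene does not react.

**Step 19**
Reactants: 28 spirolactone
Product: 29 spirolactone with free C5 primary alcohol
Conditions: DDQ (1.3 equiv), CH2Cl2/pH 7 buffer 10:1, 0 °C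
Reagents that add atoms: none
Why: Oxidative cleavage of the electron-rich 4-methoxybenzyl ether; silyl ether, acetonide and trisubstituted alkenes are untouched.

**Step 20**
Reactants: 29 C5 alcohol
Product: 30 C5 aldehyde (formyl group on C6 of the lactone)
Conditions: Dess–Martin periodinane, NaHCO3, CH2Cl2, 0 °C to rt
Reagents that add atoms: none
Why: Dess–Martin oxidation under buffered, non-basic conditions keeps the epimerisable C6 centre intact.

**Step 21**
Reactants: 30 C5 aldehyde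
Product: 31 (Z)-2-iodoprop-1-enyl lactone (C5H=C4(I)CH3, iodine cis to C6)
Conditions: Ph3P(Et)I, n-BuLi, THF, 0 °C; I2, −78 °C; NaN(SiMe3)2, −20 °C; then 30, −78 °C
Reagents that add atoms: ethyltriphenylphosphonium iodide CC[P+](c1ccccc1)(c1ccccc1)c1ccccc1.[I-]; iodine II
Why: Stork–Zhao-type iodo-Wittig olefination: the unstabilised α-iodo ylide reacts under kinetic control to give the (Z)-iodoalkene.

**Step 22**
Reactants: 31 (Z)-iodoalkene; 32 ethynyltrimethylsilane
Product: 33 (Z)-enyne, silyl-capped (C6–C5H=C4(CH3)–C3≡C2–SiMe3)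
Conditions: Pd(PPh3)4 (5 mol %), CuI (10 mol %), i-Pr2NH, THF, rt
Reagents that add atoms: none
Why: Sonogashira coupling proceeds with retention of alkene geometry and installs C2 and C3.

**Step 23**
Reactants: 33 silyl enyne
Product: 34 terminal (Z)-enyne
Conditions: K2CO3 (0.2 equiv), MeOH, 0 °C
Reagents that add atoms: none
Why: Base-catalysed methanolysis of the alkynyl C–Si bond; the hindered spirolactone and the silyl ether survive.

**Step 24**
Reactants: 34 terminal enyne
Product: 35 1-iodoalkyne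
Conditions: N-iodosuccinimide, AgNO3 (10 mol %), acetone, rt, dark
Reagents that add atoms: N-iodosuccinimide O=C1CCC(=O)N1I
Why: Electrophilic iodination of the terminal alkyne through its silver acetylide.

**Step 25**
Reactants: 35 iodoalkyne acetonide
Product: 36 C1/C10 diol (primary C1–OH, tertiary C10–OH)
Conditions: AcOH/THF/H2O 4:1:1, 35 °C
Reagents that add atoms: none
Why: Acid-catalysed acetonide hydrolysis; the hindered secondary silyl ether survives dilute acetic acid.

**Step 26**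
Reactants: 36 diol
Product: 37 C1 aldehyde with free tertiary C10 hydroxyl
Conditions: TEMPO (20 mol %), PhI(OAc)2 (1.2 equiv), CH2Cl2, rt
Reagents that add atoms: none
Why: TEMPO oxidation is selective for the primary alcohol and gives the non-enolisable α-hydroxy aldehyde without glycol cleavage.

**Step 27**
Reactants: 37 iodoalkyne aldehyde
Product: 38 ten-membered cyclic enyne diol (C1 carbinol as a mixture of epimers)
Conditions: CrCl2 (8 equiv), NiCl2 (2 mol %), THF, rt, 2 mM, slow addition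
Reagents that add atoms: none
Why: Intramolecular Nozaki–Hiyama–Kishi reaction: divalent chromium converts the iodoalkyne into an alkynylchromium species that adds chemoselectively to the aldehyde at high dilution and closes the C1–C2 bond.

**Step 28**
Reactants: 38 macrocyclic diol
Product: 39 macrocyclic α'-hydroxy ynone
Conditions: MnO2 (activated, excess), CH2Cl2, rt
Reagents that add atoms: none
Why: Selective oxidation of the propargylic secondary alcohol; the tertiary alcohol is retained and the C1 epimers converge.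

**Step 29**
Reactants: 39 ynone
Product: 40 C8-O-TBS ether of the furanone alcohol 41
Conditions: Ph3PAuNTf2 (5 mol %), toluene, rt
Reagents that add atoms: none
Why: Gold-catalysed 5-endo-dig transannular oxa-Michael cyclisation of the C10 hydroxyl onto C3 forms the 3(2H)-furanone.

**Step 30**
Reactants: 40 silyl ether
Product: 41 C8 alcohol (the target without its angeloyl group)
Conditions: HF·pyridine, pyridine, THF, 0 °C to rt
Reagents that add atoms: none
Why: Fluoride-mediated desilylation under buffered acidic conditions avoids base-induced migration of the lactone to O8.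

**Step 31**
Reactants: 41 C8 alcohol; 42 angelic acid
Product: 44 target CNP0226905.2, via mixed anhydride 43 (not isolated)
Conditions: 2,4,6-trichlorobenzoyl chloride, Et3N, toluene, rt; then 41, 75 °C
Reagents that add atoms: 2,4,6-trichlorobenzoyl chloride O=C(Cl)c1c(Cl)cc(Cl)cc1Cl (its atoms stay in 43 only)
Why: Yamaguchi-type esterification through the mixed anhydride without a nucleophilic catalyst acylates the hindered C8 alcohol and preserves the (Z)-geometry of the angelate.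

**Compound list**
1 | ethyl 4-chloro-3-oxobutanoate | CCOC(=O)CC(=O)CCl | starting material
2 | 4-methoxybenzyl alcohol | COc1ccc(CO)cc1 | starting material
3 | ethyl 4-[(4-methoxybenzyl)oxy]-3-oxobutanoate | CCOC(=O)CC(=O)COCc1ccc(OC)cc1 | intermediate
4 | ethyl (3R)-3-hydroxy-4-[(4-methoxybenzyl)oxy]butanoate | CCOC(=O)C[C@@H](O)COCc1ccc(OC)cc1 | intermediate
5 | allyl bromide (3-bromoprop-1-ene) | C=CCBr | starting material
6 | ethyl (2S,3R)-3-hydroxy-4-[(4-methoxybenzyl)oxy]-2-(prop-2-enyl)butanoate | CCOC(=O)[C@@H](CC=C)[C@@H](O)COCc1ccc(OC)cc1 | intermediate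
7 | (2S,3R)-3-hydroxy-N-methoxy-4-[(4-methoxybenzyl)oxy]-N-methyl-2-(prop-2-enyl)butanamide | CON(C)C(=O)[C@@H](CC=C)[C@@H](O)COCc1ccc(OC)cc1 | intermediate
8 | (3S,4R)-4-hydroxy-5-[(4-methoxybenzyl)oxy]-3-(prop-2-enyl)pentan-2-one | CC(=O)[C@@H](CC=C)[C@@H](O)COCc1ccc(OC)cc1 | intermediate
9 | (3S,4R)-5-[(4-methoxybenzyl)oxy]-3-(prop-2-enyl)-2,4-bis(trimethylsilyloxy)pent-1-ene | C=C(O[Si](C)(C)C)[C@@H](CC=C)[C@@H](O[Si](C)(C)C)COCc1ccc(OC)cc1 | intermediate
10 | methyl pyruvate (methyl 2-oxopropanoate) | COC(=O)C(C)=O | starting material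
11 | methyl (2R,5S,6R)-7-[(4-methoxybenzyl)oxy]-2-methyl-4-oxo-5-(prop-2-enyl)-2,6-bis(trimethylsilyloxy)heptanoate | COC(=O)[C@](C)(O[Si](C)(C)C)CC(=O)[C@@H](CC=C)[C@@H](O[Si](C)(C)C)COCc1ccc(OC)cc1 | intermediate
12 | methyl (2R,5S,6R)-2,6-dihydroxy-7-[(4-methoxybenzyl)oxy]-2-methyl-4-oxo-5-(prop-2-enyl)heptanoate | COC(=O)[C@](C)(O)CC(=O)[C@@H](CC=C)[C@@H](O)COCc1ccc(OC)cc1 | intermediate
13 | methyl (2R,4R,5R,6R)-2,4,6-trihydroxy-7-[(4-methoxybenzyl)oxy]-2-methyl-5-(prop-2-enyl)heptanoate | COC(=O)[C@](C)(O)C[C@@H](O)[C@@H](CC=C)[C@@H](O)COCc1ccc(OC)cc1 | intermediate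
14 | (3R,5R)-3-hydroxy-5-[(2R,3S)-2-hydroxy-1-[(4-methoxybenzyl)oxy]hex-5-en-3-yl]-3-methyloxolan-2-one | O=C1O[C@H](C[C@@]1(C)O)[C@@H](CC=C)[C@@H](O)COCc1ccc(OC)cc1 | intermediate
15 | (3S,4R)-4-hydroxy-3-[(2R,4R)-4-hydroxy-4-methyl-5-oxooxolan-2-yl]-5-[(4-methoxybenzyl)oxy]pentanal | O=C1O[C@H](C[C@@]1(C)O)[C@@H](CC=O)[C@@H](O)COCc1ccc(OC)cc1 | intermediate
16 | (3R,5R)-3-hydroxy-5-[(2R,3R)-5-hydroxy-2-{[(4-methoxybenzyl)oxy]methyl}oxolan-3-yl]-3-methyloxolan-2-one (lactol, both anomers) | O=C1O[C@H](C[C@@]1(C)O)[C@H]1CC(O)O[C@H]1COCc1ccc(OC)cc1 | intermediate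
17 | (3R,5R)-3-hydroxy-5-[(2R,3R)-2-{[(4-methoxybenzyl)oxy]methyl}-5-oxooxolan-3-yl]-3-methyloxolan-2-one | O=C1O[C@H](C[C@@]1(C)O)[C@H]1CC(=O)O[C@H]1COCc1ccc(OC)cc1 | intermediate
18 | (4R,5R)-5-{[(4-methoxybenzyl)oxy]methyl}-4-[(1R,3R)-1,3,4-trihydroxy-3-methylbutyl]oxolan-2-one | OC[C@](C)(O)C[C@@H](O)[C@H]1CC(=O)O[C@H]1COCc1ccc(OC)cc1 | intermediate
19 | (4R,5R)-4-{(1R)-1-hydroxy-2-[(4R)-2,2,4-trimethyl-1,3-dioxolan-4-yl]ethyl}-5-{[(4-methoxybenzyl)oxy]methyl}oxolan-2-one | CC1(C)OC[C@](C)(O1)C[C@@H](O)[C@H]1CC(=O)O[C@H]1COCc1ccc(OC)cc1 | intermediate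
20 | (4S,5R)-4-{(1R)-1-[(tert-butyldimethylsilyl)oxy]-2-[(4R)-2,2,4-trimethyl-1,3-dioxolan-4-yl]ethyl}-5-{[(4-methoxybenzyl)oxy]methyl}oxolan-2-one | CC1(C)OC[C@](C)(O1)C[C@@H](O[Si](C)(C)C(C)(C)C)[C@H]1CC(=O)O[C@H]1COCc1ccc(OC)cc1 | intermediate
21 | 4-iodobut-1-ene | C=CCCI | starting material
22 | lactone 20 with a but-3-enyl group at C11 (ring C3), trans to the C7 side chain | CC1(C)OC[C@](C)(O1)C[C@@H](O[Si](C)(C)C(C)(C)C)[C@H]1[C@H](CCC=C)C(=O)O[C@H]1COCc1ccc(OC)cc1 | intermediate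
23 | 2-methylprop-2-en-1-ol | CC(=C)CO | starting material
24 | 1-bromo-3-methylbut-2-ene | CC(C)=CCBr | starting material
25 | 6-methyl-2-methylidenehept-5-en-1-ol | CC(C)=CCCC(=C)CO | intermediate
26 | 2-(bromomethyl)-6-methylhepta-1,5-diene | CC(C)=CCCC(=C)CBr | intermediate
27 | lactone 20 with quaternary C11: but-3-enyl cis and 6-methyl-2-methylidenehept-5-enyl trans to the C7 side chain | CC1(C)OC[C@](C)(O1)C[C@@H](O[Si](C)(C)C(C)(C)C)[C@H]1[C@](CCC=C)(CC(=C)CCC=C(C)C)C(=O)O[C@H]1COCc1ccc(OC)cc1 | intermediate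
28 | spirolactone: 7-(4-methylpent-3-enyl)-2-oxaspiro[4.5]dec-7-en-1-one with CH2OPMB at ring C3 (= C6) and the (1R)-1-silyloxy-2-[(4R)-dioxolanyl]ethyl chain at ring C4 (= C7); substituents at C6 and C7 cis; ring CH2 next to the substituted alkene carbon trans to the C7 chain | CC1(C)OC[C@](C)(O1)C[C@@H](O[Si](C)(C)C(C)(C)C)[C@H]1[C@@]2(CCC=C(CCC=C(C)C)C2)C(=O)O[C@H]1COCc1ccc(OC)cc1 | intermediate
29 | spirolactone 28 with CH2OH in place of CH2OPMB (free C5 alcohol) | CC1(C)OC[C@](C)(O1)C[C@@H](O[Si](C)(C)C(C)(C)C)[C@H]1[C@@]2(CCC=C(CCC=C(C)C)C2)C(=O)O[C@H]1CO | intermediate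
30 | spirolactone with formyl group on C6 (C5 aldehyde) | CC1(C)OC[C@](C)(O1)C[C@@H](O[Si](C)(C)C(C)(C)C)[C@H]1[C@@]2(CCC=C(CCC=C(C)C)C2)C(=O)O[C@H]1C=O | intermediate
31 | spirolactone with (Z)-2-iodoprop-1-enyl on C6 (iodine cis to C6) | CC1(C)OC[C@](C)(O1)C[C@@H](O[Si](C)(C)C(C)(C)C)[C@H]1[C@@]2(CCC=C(CCC=C(C)C)C2)C(=O)O[C@H]1/C=C(/C)I | intermediate
32 | ethynyltrimethylsilane | C#C[Si](C)(C)C | starting material
33 | spirolactone with (Z)-2-methyl-4-(trimethylsilyl)but-1-en-3-ynyl on C6 | CC1(C)OC[C@](C)(O1)C[C@@H](O[Si](C)(C)C(C)(C)C)[C@H]1[C@@]2(CCC=C(CCC=C(C)C)C2)C(=O)O[C@H]1/C=C(/C)C#C[Si](C)(C)C | intermediate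
34 | spirolactone with (Z)-2-methylbut-1-en-3-ynyl on C6 (terminal alkyne) | CC1(C)OC[C@](C)(O1)C[C@@H](O[Si](C)(C)C(C)(C)C)[C@H]1[C@@]2(CCC=C(CCC=C(C)C)C2)C(=O)O[C@H]1/C=C(/C)C#C | intermediate
35 | spirolactone with (Z)-4-iodo-2-methylbut-1-en-3-ynyl on C6 | CC1(C)OC[C@](C)(O1)C[C@@H](O[Si](C)(C)C(C)(C)C)[C@H]1[C@@]2(CCC=C(CCC=C(C)C)C2)C(=O)O[C@H]1/C=C(/C)C#CI | intermediate
36 | iodoalkyne 35 with the acetonide removed (C1 primary and C10 tertiary hydroxyls free, C10 R) | OC[C@](C)(O)C[C@@H](O[Si](C)(C)C(C)(C)C)[C@H]1[C@@]2(CCC=C(CCC=C(C)C)C2)C(=O)O[C@H]1/C=C(/C)C#CI | intermediate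
37 | iodoalkyne with C1 aldehyde and free tertiary C10 hydroxyl | O=C[C@](C)(O)C[C@@H](O[Si](C)(C)C(C)(C)C)[C@H]1[C@@]2(CCC=C(CCC=C(C)C)C2)C(=O)O[C@H]1/C=C(/C)C#CI | intermediate
38 | ten-membered (4Z)-cyclodec-4-en-2-yne-1,10-diol (C1 epimers) fused to the spirolactone at C6/C7, with C8-OTBS | CC(C)(C)[Si](C)(C)O[C@@H]1C[C@@](C)(O)C(O)C#C/C(C)=C\[C@@H]2OC(=O)[C@]3(CCC=C(CCC=C(C)C)C3)[C@@H]21 | intermediate
39 | macrocyclic ynone (C1 ketone) with free tertiary C10 hydroxyl and C8-OTBS | CC(C)(C)[Si](C)(C)O[C@@H]1C[C@@](C)(O)C(=O)C#C/C(C)=C\[C@@H]2OC(=O)[C@]3(CCC=C(CCC=C(C)C)C3)[C@@H]21 | intermediate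
40 | C8-O-tert-butyldimethylsilyl ether of 41 | CC(C)(C)[Si](C)(C)O[C@@H]1C[C@@]2(C)OC(=CC2=O)/C(C)=C\[C@@H]2OC(=O)[C@]3(CCC=C(CCC=C(C)C)C3)[C@@H]21 | intermediate
41 | C8 alcohol: the target lacking its angeloyl group (6S,7R,8R,10R,11S; 4Z) | O[C@@H]1C[C@@]2(C)OC(=CC2=O)/C(C)=C\[C@@H]2OC(=O)[C@]3(CCC=C(CCC=C(C)C)C3)[C@@H]21 | intermediate
42 | angelic acid ((Z)-2-methylbut-2-enoic acid) | C/C=C(/C)C(=O)O | starting material
43 | angelic 2,4,6-trichlorobenzoic anhydride | C/C=C(/C)C(=O)OC(=O)c1c(Cl)cc(Cl)cc1Cl | intermediate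
44 | CNP0226905.2 (C8 angelate; 6S,7R,8R,10R,11S; 4Z) | C/C=C(/C)C(=O)O[C@@H]1C[C@@]2(C)OC(=CC2=O)/C(C)=C\[C@@H]2OC(=O)[C@]3(CCC=C(CCC=C(C)C)C3)[C@@H]21 | target

**Totals**
Total step count: 31. Longest linear sequence: 29 steps (steps 1–14 and 17–31; steps 15–16 make bromide 26).

**Three steps most likely to fail, with fallbacks**

Step 27 (closure of the strained ten-membered enyne ring; oligomerisation may win). The fallback closes the ring at C4=C5 by metathesis instead; it sets out from 30 and comes back at 40. Aldehyde 30 is methylenated (Ph3P=CH2, THF, −78 °C) to the C6-vinyl spirolactone F6. Aqueous AcOH removes the acetonide to give the diol F7, and TEMPO/PhI(OAc)2 gives the α-hydroxy aldehyde F8. Lithium 3-methylbut-3-en-1-ynide (2.5 equiv, THF, −78 °C) adds to give the propargylic diol F9, which MnO2 oxidises to the ynone F10. Ph3PAuNTf2 closes the 5-isopropenyl furanone F11. Ring-closing metathesis of the isopropenyl and vinyl groups (second-generation Hoveyda–Grubbs catalyst, toluene, 80 °C, 1 mM) then forms C4=C5, cis by constraint of the nine-membered oxacycle, and gives 40.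

Step 21 (base-sensitive α-acyloxy aldehyde; Z-selectivity and yield of the iodo-Wittig reaction vary). The fallback builds the same alkene by stepwise cross-coupling; it sets out from 30 and comes back at 33. Ramirez olefination (CBr4, PPh3, Zn, CH2Cl2, 0 °C) gives the 1,1-dibromoalkene F4. Trans-selective Negishi monomethylation (Me2Zn, Pd(P(t-Bu)3)2 cat., THF, 0 °C) replaces the bromine trans to C6 and gives the (Z)-bromoalkene F5. Sonogashira coupling of the remaining bromide with 32 (Pd(PPh3)4, CuI, i-Pr2NH, 50 °C) proceeds with retention and gives 33.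

Step 14 (alkylation with an unactivated homoallylic iodide; elimination to butadiene and low conversion). The fallback brings in the same four carbons by conjugate addition; it sets out from 20 and comes back at 27, leaving out 22. Lactone 20 is aminomethylated (LiN(i-Pr)2, then Me2N=CH2 iodide) to the Mannich base F1. Quaternisation with MeI and elimination with NaHCO3 give the α-methylidene lactone F2. Copper-mediated 1,4-addition of allylmagnesium bromide (CuBr·SMe2, Me3SiCl, THF, −78 °C) gives the silyl ketene acetal F3. Its lithium enolate (MeLi, THF, 0 °C) is alkylated with 26 (DMPU, −78 to −20 °C) on the face opposite the C7 side chain and gives 27.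

**Further compounds**
F1 | step 14 | lactone 20 with CH2NMe2 at C11, trans to the C7 side chain (Mannich base) | CC1(C)OC[C@](C)(O1)C[C@@H](O[Si](C)(C)C(C)(C)C)[C@H]1[C@H](CN(C)C)C(=O)O[C@H]1COCc1ccc(OC)cc1
F2 | step 14 | lactone 20 with exocyclic methylidene at C11 (α-methylidene lactone) | CC1(C)OC[C@](C)(O1)C[C@@H](O[Si](C)(C)C(C)(C)C)[C@H]1C(=C)C(=O)O[C@H]1COCc1ccc(OC)cc1
F3 | step 14 | trimethylsilyl ketene acetal of the C11-(but-3-enyl) lactone | CC1(C)OC[C@](C)(O1)C[C@@H](O[Si](C)(C)C(C)(C)C)[C@H]1C(CCC=C)=C(O[Si](C)(C)C)O[C@H]1COCc1ccc(OC)cc1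
F4 | step 21 | spirolactone with 2,2-dibromoethenyl on C6 | CC1(C)OC[C@](C)(O1)C[C@@H](O[Si](C)(C)C(C)(C)C)[C@H]1[C@@]2(CCC=C(CCC=C(C)C)C2)C(=O)O[C@H]1C=C(Br)Br
F5 | step 21 | spirolactone with (Z)-2-bromoprop-1-enyl on C6 (bromine cis to C6) | CC1(C)OC[C@](C)(O1)C[C@@H](O[Si](C)(C)C(C)(C)C)[C@H]1[C@@]2(CCC=C(CCC=C(C)C)C2)C(=O)O[C@H]1/C=C(/C)Br
F6 | step 27 | spirolactone with vinyl on C6 (acetonide and silyl ether kept) | CC1(C)OC[C@](C)(O1)C[C@@H](O[Si](C)(C)C(C)(C)C)[C@H]1[C@@]2(CCC=C(CCC=C(C)C)C2)C(=O)O[C@H]1C=C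
F7 | step 27 | C6-vinyl spirolactone with free C1/C10 diol | OC[C@](C)(O)C[C@@H](O[Si](C)(C)C(C)(C)C)[C@H]1[C@@]2(CCC=C(CCC=C(C)C)C2)C(=O)O[C@H]1C=C
F8 | step 27 | C6-vinyl spirolactone with C1 aldehyde and tertiary C10 hydroxyl | O=C[C@](C)(O)C[C@@H](O[Si](C)(C)C(C)(C)C)[C@H]1[C@@]2(CCC=C(CCC=C(C)C)C2)C(=O)O[C@H]1C=C
F9 | step 27 | propargylic diol from addition of 3-methylbut-3-en-1-ynyl to C1 (C1 epimers) | CC(=C)C#CC(O)[C@](C)(O)C[C@@H](O[Si](C)(C)C(C)(C)C)[C@H]1[C@@]2(CCC=C(CCC=C(C)C)C2)C(=O)O[C@H]1C=C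
F10 | step 27 | acyclic α'-hydroxy ynone (C1 ketone) carrying the isopropenyl alkyne | CC(=C)C#CC(=O)[C@](C)(O)C[C@@H](O[Si](C)(C)C(C)(C)C)[C@H]1[C@@]2(CCC=C(CCC=C(C)C)C2)C(=O)O[C@H]1C=C
F11 | step 27 | (2R)-2-methyl-5-(prop-1-en-2-yl)furan-3(2H)-one linked through its C2 (= C10) via CH2 to the C8-silyloxy carbon of the C6-vinyl spirolactone | CC(=C)C1=CC(=O)[C@](C)(O1)C[C@@H](O[Si](C)(C)C(C)(C)C)[C@H]1[C@@]2(CCC=C(CCC=C(C)C)C2)C(=O)O[C@H]1C=C
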